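**Retrosynthetic overview**

1. The target is (2S)-5-hydroxy-6,7,3',4'-tetramethoxyflavanone; the free C5–OH is uncovered last from the pentamethyl ether by chelation-controlled cleavage of the methyl ether peri to the C4 carbonyl.
2. Key disconnection: both bonds joining ring A to the pyranone ring, C8a–O1 and C4a–C4, are cut together. This gives 3,4,5-trimethoxybenzyne and the four-atom unit O1–C2–C3–C4 as an (S)-β-silyloxy N,N-dimethylamide that already carries C2 and ring B.
3. Enabling feature: C8a and C4a are neighbouring ring A carbons (an aryne retron), and C4a is flanked by the C5 oxygen, which polarizes the aryne so that oxygen adds at C8a and the carbanion appears at C4a. O1 and the C4 carbonyl are 1,3-related through C2–C3, so this carbanion reaches the acyl carbon through a six-membered ring.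
4. Fragments: the aryne precursor comes from 3,4,5-trimethoxyphenol (bromination, retro-Brook/triflation). The chain comes from methyl 3,4-dimethoxybenzoate and N,N-dimethylacetamide (Claisen), with C2 set by ketoreductase reduction, then O-silylation.
5. Ring order: rings A and B are bought as arenes; the pyranone ring (ring C) is the only ring made, in the key step.

Key step: step 6

Remark: the target is the (2S)-flavanone. The carbinol carbon of the open-chain precursors has the same descriptor, because the ranking O > aryl > CH2 > H is the same in both.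

**Step 1**
Reactants: 1 3,4,5-trimethoxyphenol
Product: 2 2-bromo-3,4,5-trimethoxyphenol
Conditions: NBS (1.0 equiv), CH2Cl2, −40 → 0 °C
Reagents that add atoms: N-bromosuccinimide, O=C1CCC(=O)N1Br
Why: Electrophilic aromatic bromination ortho to the free hydroxyl group should give the monobromide, since the two open ring positions are equivalent and one equivalent of NBS at low temperature limits dibromination.

**Step 2**
Reactants: 2 2-bromo-3,4,5-trimethoxyphenol
Product: 5 3,4,5-trimethoxy-2-(trimethylsilyl)phenyl trifluoromethanesulfonate, via aryl trimethylsilyl ether 3 (not isolated), via lithium 2-silylphenoxide 4 (not isolated)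
Conditions: HMDS, THF, 65 °C, then evaporate; n-BuLi (1.1 equiv), THF, −95 → −78 °C; Tf2O (1.2 equiv), −95 °C → rt
Reagents that add atoms: hexamethyldisilazane, C[Si](C)(C)N[Si](C)(C)C; trifluoromethanesulfonic anhydride, O=S(=O)(OS(=O)(=O)C(F)(F)F)C(F)(F)F
Why: O-silylation, bromine–lithium exchange, anionic 1,3-shift of silicon from oxygen to carbon (retro-Brook rearrangement) and O-triflation of the resulting phenoxide are the standard sequence to 2-(trimethylsilyl)aryl triflates and should proceed likewise here.

**Step 3**
Reactants: 6 methyl 3,4-dimethoxybenzoate; 7 N,N-dimethylacetamide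
Product: 9 3-(3,4-dimethoxyphenyl)-N,N-dimethyl-3-oxopropanamide, via lithium enolate of N,N-dimethylacetamide 8 (not isolated)
Conditions: LiN(i-Pr)2 (2.2 equiv), 7 (2.2 equiv), THF, −78 °C; then 6 (1.0 equiv), −78 → 0 °C; 1 M HCl (aq)
Reagents that add atoms: none
Why: Crossed Claisen condensation of the amide enolate with a non-enolizable aromatic ester should give the β-keto amide, driven by deprotonation of the product by the second equivalent of enolate.

**Step 4**
Reactants: 9 3-(3,4-dimethoxyphenyl)-N,N-dimethyl-3-oxopropanamide
Product: 10 (3S)-3-(3,4-dimethoxyphenyl)-3-hydroxy-N,N-dimethylpropanamide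
Conditions: ketoreductase (Prelog-selective, NADPH-dependent), NADP+ (cat.), 2-propanol (10% v/v), KH2PO4/K2HPO4 buffer pH 7.0, 30 °C
Reagents that add atoms: none
Why: Enzymatic carbonyl reduction (ketoreductase class, cofactor recycled by 2-propanol) should deliver hydride from NADPH to the Re face of the aryl ketone held in the active site, which sets the carbinol center as S, and aryl β-keto N,N-dialkylamides are accepted substrates of this enzyme class.

**Step 5**
Reactants: 10 (3S)-3-(3,4-dimethoxyphenyl)-3-hydroxy-N,N-dimethylpropanamide
Product: 11 (3S)-3-(3,4-dimethoxyphenyl)-N,N-dimethyl-3-[(trimethylsilyl)oxy]propanamide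
Conditions: HMDS (1.0 equiv), Me3SiCl (5 mol %), CH2Cl2, 23 °C; volatiles removed in vacuo, used without chromatography
Reagents that add atoms: hexamethyldisilazane, C[Si](C)(C)N[Si](C)(C)C
Why: O-Silylation with HMDS should convert the alcohol into a fluoride-labile latent alkoxide and remove the only acidic proton before the aryne step, without touching the stereocenter.

**Step 6**
Reactants: 11 (3S)-3-(3,4-dimethoxyphenyl)-N,N-dimethyl-3-[(trimethylsilyl)oxy]propanamide; 5 3,4,5-trimethoxy-2-(trimethylsilyl)phenyl trifluoromethanesulfonate
Product: 14 (2S)-2-(3,4-dimethoxyphenyl)-5,6,7-trimethoxy-2,3-dihydro-4H-chromen-4-one, via 3,4,5-trimethoxybenzyne 12 (not isolated), via potassium hemiaminal alkoxide 13 (not isolated)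
Conditions: 5 (1.5 equiv), KF (4 equiv), 18-crown-6 (4 equiv), dry THF (no protic additive), 0 → 23 °C; then 1 M HCl (aq), 0 °C
Reagents that add atoms: none
Why: Proposed new method: fluoride should unmask the alkoxide of 11 and, from 5, the aryne 12; the alkoxide oxygen adds to the aryne carbon remote from the flanking methoxy group (future C8a), and the aryl carbanion thus formed ortho to that methoxy group (future C4a) attacks the tethered amide carbonyl to give the tetrahedral alkoxide 13, which releases dimethylamine and the ketone only on the cold acid quench. The closest known reaction types are the fluoride-mediated annulation of arynes with ortho-hydroxy or ortho-amino benzoates to xanthones and acridones (aryl–heteroatom and aryl–acyl bonds made in one pot) and the insertion of arynes into the N–C(O) bond of NH β-lactams; new here are the aliphatic secondary alkoxide as nucleophile and the tertiary amide as acyl acceptor. The pyranone ring closes by a 6-exo-trig addition of the aryl carbanion to the C=O group. No stereocenter of the product is formed in this step: C2 comes from 10 and keeps its configuration because only its O–Si bond, not its C–O bond, takes part, and the transient C4 hemiaminal center is destroyed at work-up. The step needs regioselective addition to the aryne, which the inductive distortion of the triple bond by the adjacent C3 methoxy group should secure, and acylation of the aryl anion faster than protonation or elimination, which the absence of any O–H or N–H proton, the low α-C–H acidity of the amide and the masking of the ketone as 13 (no enolate, hence no base-induced retro-oxa-Michael opening and racemization) should secure.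

**Step 7**
Reactants: 14 (2S)-2-(3,4-dimethoxyphenyl)-5,6,7-trimethoxy-2,3-dihydro-4H-chromen-4-one
Product: 15 (2S)-2-(3,4-dimethoxyphenyl)-5-hydroxy-6,7-dimethoxy-2,3-dihydro-4H-chromen-4-one
Conditions: BCl3 (1.2 equiv, 1 M in CH2Cl2), CH2Cl2, −78 → 0 °C; then H2O, 0 °C
Reagents that add atoms: none
Why: Chelation-controlled ether cleavage: boron should bind the C4 carbonyl oxygen and the peri C5 methoxy oxygen in a six-membered chelate so that chloride removes only that methyl group, while the cold, non-basic medium leaves C2 unchanged.

**Compound list**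

1 | 3,4,5-trimethoxyphenol | COc1cc(O)cc(OC)c1OC | starting material
2 | 2-bromo-3,4,5-trimethoxyphenol | COc1cc(O)c(Br)c(OC)c1OC | intermediate
3 | (2-bromo-3,4,5-trimethoxyphenoxy)trimethylsilane (formed in the flask, not isolated) | COc1cc(O[Si](C)(C)C)c(Br)c(OC)c1OC | intermediate
4 | lithium 3,4,5-trimethoxy-2-(trimethylsilyl)phenoxide (formed in the flask, not isolated) | COc1cc([O-])c([Si](C)(C)C)c(OC)c1OC.[Li+] | intermediate
5 | 3,4,5-trimethoxy-2-(trimethylsilyl)phenyl trifluoromethanesulfonate | COc1cc(OS(=O)(=O)C(F)(F)F)c([Si](C)(C)C)c(OC)c1OC | intermediate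
6 | methyl 3,4-dimethoxybenzoate | COC(=O)c1ccc(OC)c(OC)c1 | starting material
7 | N,N-dimethylacetamide | CC(=O)N(C)C | starting material
8 | lithium enolate of N,N-dimethylacetamide (formed in the flask, not isolated) | C=C([O-])N(C)C.[Li+] | intermediate
9 | 3-(3,4-dimethoxyphenyl)-N,N-dimethyl-3-oxopropanamide | COc1ccc(C(=O)CC(=O)N(C)C)cc1OC | intermediate
10 | (3S)-3-(3,4-dimethoxyphenyl)-3-hydroxy-N,N-dimethylpropanamide | COc1ccc([C@@H](O)CC(=O)N(C)C)cc1OC | intermediate
11 | (3S)-3-(3,4-dimethoxyphenyl)-N,N-dimethyl-3-[(trimethylsilyl)oxy]propanamide | COc1ccc([C@@H](O[Si](C)(C)C)CC(=O)N(C)C)cc1OC | intermediate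
12 | 3,4,5-trimethoxybenzyne (formed in the flask, not isolated) | COC1=C(OC)C(OC)=CC#C1 | intermediate
13 | potassium (2S)-4-(dimethylamino)-2-(3,4-dimethoxyphenyl)-5,6,7-trimethoxy-3,4-dihydro-2H-chromen-4-olate, either configuration at C4 (formed in the flask, not isolated) | COc1ccc([C@@H]2CC([O-])(N(C)C)c3c(cc(OC)c(OC)c3OC)O2)cc1OC.[K+] | intermediate
14 | (2S)-2-(3,4-dimethoxyphenyl)-5,6,7-trimethoxy-2,3-dihydro-4H-chromen-4-one | COc1ccc([C@@H]2CC(=O)c3c(cc(OC)c(OC)c3OC)O2)cc1OC | intermediate
15 | (2S)-2-(3,4-dimethoxyphenyl)-5-hydroxy-6,7-dimethoxy-2,3-dihydro-4H-chromen-4-one | COc1ccc([C@@H]2CC(=O)c3c(cc(OC)c(OC)c3O)O2)cc1OC | target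

**Step count and risks**

Total step count: 7. Longest linear sequence: 5 steps (steps 3, 4, 5, 6, 7).

The three steps most likely to fail:

**Step 6 (proposed new method).** Several processes could defeat it:
- protonation of the aryl anion, or its proton abstraction from the amide α-CH2 followed by loss of the aryloxide, instead of acylation;
- attack of the alkoxide at the sulfur of the triflate;
- retro-aldol cleavage of the free alkoxide;
- early collapse of the tetrahedral adduct, followed by base-induced opening of the pyranone ring and loss of configuration at C2.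

The fallback uses known chemistry and forms the two bonds in separate steps. It sets out from 2 and 9 and comes back to the route at 14. The ketone 9 would be reduced with an enantiocomplementary (anti-Prelog) ketoreductase to (3R)-3-(3,4-dimethoxyphenyl)-3-hydroxy-N,N-dimethylpropanamide F1. Mitsunobu etherification of F1 with the bromophenol 2 (PPh3, DIAD, toluene, 0 °C) should give, with inversion, (3S)-3-(2-bromo-3,4,5-trimethoxyphenoxy)-3-(3,4-dimethoxyphenyl)-N,N-dimethylpropanamide F2. Bromine–lithium exchange (n-BuLi, THF, −100 °C) and Parham-type cyclization of the aryllithium onto the amide, followed by cold aqueous acid, should then give 14.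

**Step 7.** Regioselectivity could be lost through further cleavage of the C6 methoxy group via the boron phenoxide, or of the ring B methyl ethers. Configuration at C2 could erode through Lewis-acid-promoted opening and re-closure of the pyranone ring.

The fallback changes the protecting-group plan so that the C5 oxygen is carried as a benzyl ether. It sets out from 11 and comes back to the route at 15.
- Purchased 2-hydroxy-3,4-dimethoxybenzaldehyde F3 would be benzylated (BnBr, K2CO3, DMF) to 2-(benzyloxy)-3,4-dimethoxybenzaldehyde F4.
- Baeyer–Villiger oxidation and hydrolysis of the formate (mCPBA, CH2Cl2; then NaOH, MeOH/H2O) should give 2-(benzyloxy)-3,4-dimethoxyphenol F5.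
- Bromination at the only free position ortho to the hydroxyl group (NBS) should give 2-(benzyloxy)-6-bromo-3,4-dimethoxyphenol F6.
- The silylation, retro-Brook and triflation sequence of step 2 should give 2-(benzyloxy)-3,4-dimethoxy-6-(trimethylsilyl)phenyl trifluoromethanesulfonate F7.
- F7 gives the same type of aryne, with the benzyloxy group next to the triple bond, so the annulation of step 6 with 11 should give (2S)-5-(benzyloxy)-2-(3,4-dimethoxyphenyl)-6,7-dimethoxy-2,3-dihydro-4H-chromen-4-one F8.
- Hydrogenolysis (H2, Pd/C, EtOAc, 23 °C) should then give 15 under neutral conditions.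

**Step 2.** The silyl shift from oxygen to the crowded carbon between two oxygen substituents could be incomplete, or the aryllithium could be protonated before the shift, giving unsilylated triflate.

The fallback replaces halogen–metal exchange by carbamate-directed ortho-metalation. It sets out from 1 and comes back to the route at 5. Phenol 1 would be converted with isopropyl isocyanate (Et3N cat., CH2Cl2) into 3,4,5-trimethoxyphenyl N-(propan-2-yl)carbamate F9. In situ N-silylation (TBSOTf, TMEDA), ortho-lithiation (n-BuLi, TMEDA, Et2O, −78 °C) and a Me3SiCl quench should give 3,4,5-trimethoxy-2-(trimethylsilyl)phenyl N-(propan-2-yl)carbamate F10. Carbamate cleavage (Et2NH, DBU, MeCN, 40 °C) to 3,4,5-trimethoxy-2-(trimethylsilyl)phenol F11, followed by triflation with PhNTf2 in the same pot, should give 5.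

**Further compounds**

F1 | step 6 | (3R)-3-(3,4-dimethoxyphenyl)-3-hydroxy-N,N-dimethylpropanamide | COc1ccc([C@H](O)CC(=O)N(C)C)cc1OC
F2 | step 6 | (3S)-3-(2-bromo-3,4,5-trimethoxyphenoxy)-3-(3,4-dimethoxyphenyl)-N,N-dimethylpropanamide | COc1ccc([C@@H](Oc2cc(OC)c(OC)c(OC)c2Br)CC(=O)N(C)C)cc1OC
F3 | step 7 | 2-hydroxy-3,4-dimethoxybenzaldehyde (purchased starting material of this fallback) | COc1ccc(C=O)c(O)c1OC
F4 | step 7 | 2-(benzyloxy)-3,4-dimethoxybenzaldehyde | COc1ccc(C=O)c(OCc2ccccc2)c1OC
F5 | step 7 | 2-(benzyloxy)-3,4-dimethoxyphenol | COc1ccc(O)c(OCc2ccccc2)c1OC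
F6 | step 7 | 2-(benzyloxy)-6-bromo-3,4-dimethoxyphenol | COc1cc(Br)c(O)c(OCc2ccccc2)c1OC
F7 | step 7 | 2-(benzyloxy)-3,4-dimethoxy-6-(trimethylsilyl)phenyl trifluoromethanesulfonate | COc1cc([Si](C)(C)C)c(OS(=O)(=O)C(F)(F)F)c(OCc2ccccc2)c1OC
F8 | step 7 | (2S)-5-(benzyloxy)-2-(3,4-dimethoxyphenyl)-6,7-dimethoxy-2,3-dihydro-4H-chromen-4-one | COc1ccc([C@@H]2CC(=O)c3c(cc(OC)c(OC)c3OCc4ccccc4)O2)cc1OC
F9 | step 2 | 3,4,5-trimethoxyphenyl N-(propan-2-yl)carbamate | COc1cc(OC(=O)NC(C)C)cc(OC)c1OC
F10 | step 2 | 3,4,5-trimethoxy-2-(trimethylsilyl)phenyl N-(propan-2-yl)carbamate | COc1cc(OC(=O)NC(C)C)c([Si](C)(C)C)c(OC)c1OC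
F11 | step 2 | 3,4,5-trimethoxy-2-(trimethylsilyl)phenol | COc1cc(O)c([Si](C)(C)C)c(OC)c1OC
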